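(The numbers in the tables come from a simulation for substances that don't exist; the scatter is artificial.)

Read this flask by its split, the G formed per X formed, rather than by its clock.

- blue: L 0.10 M (fed, over 40 min); Z 1.8 equiv; run made earlier
- flask: L 0.050 M (fed, over 40 min); Z 1.80 equiv; time 6.0 d

blue run (percent of the L charged)

| time / h | X / % | G / % |
|---|---|---|
| 2.50 | 17.9 | 0 |
| 5.00 | 27.1 | 0.4 |
| 12.0 | 39.9 | 2.9 |
| 30.0 | 56.6 | 12.6 |

(standard deviation of a reading: 0.5 percentage points)

1. concentration of X at 6.0 d, in M
2. concentration of G at 6.0 d, in M

I began with the clock. If every step is a meeting of two molecules, charge times time is what counts, and at equal equivalents the flask at 6.0 d stood at 2.40 times the clock of the last blue reading. The feed was short against that. In blue at 30.0 h, 30.8% of L had not appeared as X or G. Letting that fraction fall at a steady logarithmic pace gave 94.1% as X plus G in the flask. My objection was that this pace might slacken as Z is used up, but I could not size that from one run, so I kept the figure as an estimate.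

The split s was harder. The last blue reading gave s = 0.223, which I judged low because G lagged, and the last interval gave 0.581, which I judged high for a whole run. I took their midpoint on a logarithmic scale. But that was a blue split, and the flask held less Z. One run cannot show an order, so I wagered that G needed one more Z than X, and carried σ, the split per molar of Z charged, 2.00 M⁻¹, a kind of selectivity factor. For the flask this gave s = 0.180, so X 0.0399 M and G 0.00717 M.

The forecast gave 0.025 M and 0.02 M, a split of 0.800, on the ground that “halving the concentrations doubles the timescale”.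

The flask gave 0.0391 M and 0.00820 M, a split of 0.210.

    L + Z ⇌ J (K = 11.0 M⁻¹, k = 4.62 × 10⁻⁴ M⁻¹ s⁻¹)
    L + Z → X (k = 2.11 × 10⁻⁴ M⁻¹ s⁻¹)
    Z + J → D (k = 1.10 × 10⁻⁴ M⁻¹ s⁻¹)
    D ⇌ Q (K = 16.0, k = 1.49 × 10⁻⁴ s⁻¹)
    Q ⇌ G (K = 6.60, k = 1.88 × 10⁻⁵ s⁻¹)

In this scheme X takes one Z, and the path to G through J takes a second. Read back from the flask, σ is 2.33 M⁻¹, against my 2.00 M⁻¹. For the neighbour with 1.10 equiv of Z, my σ gives s = 0.110. That flask computed to 0.0366 M and 0.00383 M, a split of 0.105.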